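**Plan**

1. Locants (germacrane type): ring C1–C10, with C1 the ring =CH, C2 the CH2 beside it, C3 the tiglate carbinol, C4 (methyl C15) and C5 the oxirane carbons, C6 the acetate carbinol, C7 the CH bearing the isopropenyl group (C11–C13), C8/C9 CH2, and C10 the methyl-bearing (C14) alkene carbon.
2. Retrosynthesis: acetate, oxirane oxygen and tiglate are removed to the ring allylic alcohol. Its C3 carbinol sits on the methyl-bearing end of an E-trisubstituted C4=C5 olefin inside the ten-membered ring, which is the retron of a reductive aldehyde–alkyne coupling. The ring is therefore cut at C3–C4 to an acyclic ynal (C3 aldehyde; methyl-capped alkyne C15–C4≡C5). The chain is then cut at C9–C10 (sp3–sp2 coupling), C6–C7 (aldol) and C11–C12/C11=C13 (acyl to isopropenyl).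
3. Forward: crotonate aldol with but-2-ynal (C6–C7) → Weinreb amide and silyl ether → B-alkyl Suzuki coupling with (E)-4-iodopent-3-en-1-ol (C9–C10, brings the E-C1=C10 olefin) → methyl ketone → isopropenyl → ynal → nickel-catalysed reductive macrocyclisation closes the carbocycle at C3–C4 → C3 adjusted via the enone → tiglate → oxirane (second ring) → acetate.
4. Stereochemistry: C6 and C7 come from the (R)-4-benzyloxazolidinone syn-aldol. C3 is set by CBS reduction of the ring enone, so both ring-closure epimers converge. C4 and C5 are relayed from C6–OH in a matched titanium/D-tartrate epoxidation. E-C1=C10 comes from syn-hydrozirconation/iodination and stereoretentive coupling, E-C4=C5 from syn addition of C3 and H across the alkyne, and the tiglate geometry is bought.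

Key step: step 10

Remark: but-2-ynal is taken as a purchased aldehyde (it can also be liberated from its commercial diethyl acetal just before use); C6 keeps one spatial arrangement throughout, but its CIP descriptor reads S in the ring dienes and R once the oxirane is present.

**Route**

Step 1
Reactants: 1 pent-3-yn-1-ol
Product: 3 (E)-4-iodopent-3-en-1-ol, via alkenylzirconocene 2 (not isolated)
Conditions: Cp2Zr(H)Cl (2.5 equiv), THF, rt → 40 °C; then I2, 0 °C
Reagents that add atoms: iodine, II
Why: Hydrozirconation with the Schwartz reagent is a syn addition that, with excess reagent, places zirconium on the less hindered methyl-capped alkyne carbon, and iodinolysis with retention should give the E-alkenyl iodide (the hydroxyl travels as its zirconium alkoxide and is freed on work-up).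

Step 2
Reactants: 4 (R)-4-benzyloxazolidin-2-one; 5 (E)-but-2-enoyl chloride
Product: 7 (R)-4-benzyl-3-[(E)-but-2-enoyl]oxazolidin-2-one, via lithium oxazolidinide 6 (not isolated)
Conditions: n-BuLi, THF, −78 °C; then 5, −78 → 0 °C
Reagents that add atoms: none
Why: N-Acylation of the lithiated oxazolidinone with an acid chloride is the standard entry to Evans imides and leaves the E-crotonyl olefin untouched.

Step 3
Reactants: 7 (R)-4-benzyl-3-[(E)-but-2-enoyl]oxazolidin-2-one; 8 but-2-ynal
Product: 11 (R)-4-benzyl-3-[(2R,3R)-2-ethenyl-3-hydroxyhex-4-ynoyl]oxazolidin-2-one, via boron dienolate 9 (not isolated), via boron aldolate 10 (not isolated)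
Conditions: Bu2BOTf, Et3N, CH2Cl2, −78 → 0 °C; 8, −78 °C; then pH 7 buffer, MeOH, H2O2, 0 °C
Reagents that add atoms: none
Why: Evans boron aldol in its crotonate (dienolate) form: the Z-dibutylboron dienolate reacts at its α-carbon through a chair Zimmerman–Traxler transition state on the face away from the benzyl group, which should give the syn adduct with C7 (vinyl-bearing) and C6 (carbinol) configured as in the target.

Step 4
Reactants: 11 (R)-4-benzyl-3-[(2R,3R)-2-ethenyl-3-hydroxyhex-4-ynoyl]oxazolidin-2-one
Product: 12 (2R,3R)-2-ethenyl-3-hydroxy-N-methoxy-N-methylhex-4-ynamide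
Conditions: MeNH(OMe)·HCl, AlMe3, CH2Cl2, −20 → 0 °C
Reagents that add atoms: N,O-dimethylhydroxylamine hydrochloride, CNOC.Cl
Why: Aluminium-amide transamidation of the β-hydroxy imide (Weinreb amide formation) is assisted by the free hydroxyl, releases the auxiliary for recovery, and is not basic enough to epimerise C7 or move the vinyl group into conjugation.

Step 5
Reactants: 12 (2R,3R)-2-ethenyl-3-hydroxy-N-methoxy-N-methylhex-4-ynamide
Product: 13 (2R,3R)-3-(tert-butyldimethylsilyloxy)-2-ethenyl-N-methoxy-N-methylhex-4-ynamide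
Conditions: TBSOTf, 2,6-lutidine, CH2Cl2, −78 → 0 °C
Reagents that add atoms: tert-butyldimethylsilyl triflate, CC(C)(C)[Si](C)(C)OS(=O)(=O)C(F)(F)F
Why: Silyl triflate/lutidine silylation protects the propargylic C6 hydroxyl for the organometallic steps that follow without touching C7.

Step 6
Reactants: 13 (2R,3R)-3-(tert-butyldimethylsilyloxy)-2-ethenyl-N-methoxy-N-methylhex-4-ynamide; 3 (E)-4-iodopent-3-en-1-ol
Product: 15 (2R,5E)-2-[(1R)-1-(tert-butyldimethylsilyloxy)but-2-yn-1-yl]-8-hydroxy-N-methoxy-N,5-dimethyloct-5-enamide, via B-alkyl-9-BBN 14 (not isolated)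
Conditions: 9-BBN-H, THF, 0 °C → rt; then 3, Pd(dppf)Cl2 (cat.), AsPh3 (cat.), Cs2CO3, DMF–H2O, rt
Reagents that add atoms: none
Why: B-alkyl Suzuki–Miyaura coupling: 9-BBN adds anti-Markovnikov to the monosubstituted vinyl group much faster than to the hindered internal alkyne, and the alkylborane should couple with the alkenyl iodide with retention of E geometry, forming C9–C10 and the C1=C10 olefin.

Step 7
Reactants: 15 (2R,5E)-2-[(1R)-1-(tert-butyldimethylsilyloxy)but-2-yn-1-yl]-8-hydroxy-N-methoxy-N,5-dimethyloct-5-enamide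
Product: 16 (3R,6E)-3-[(1R)-1-(tert-butyldimethylsilyloxy)but-2-yn-1-yl]-9-hydroxy-6-methylnon-6-en-2-one
Conditions: MeMgBr (4 equiv), THF, −20 → 0 °C; NH4Cl (aq)
Reagents that add atoms: methylmagnesium bromide, C[Mg]Br
Why: Grignard addition to the Weinreb amide stops at the chelated tetrahedral adduct, which collapses to the methyl ketone only on work-up (one equivalent is spent on the free hydroxyl).

Step 8
Reactants: 16 (3R,6E)-3-[(1R)-1-(tert-butyldimethylsilyloxy)but-2-yn-1-yl]-9-hydroxy-6-methylnon-6-en-2-one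
Product: 17 (3E,7S,8R)-8-(tert-butyldimethylsilyloxy)-4-methyl-7-(prop-1-en-2-yl)undec-3-en-9-yn-1-ol
Conditions: Ph3PCH3Br, KOt-Bu, THF, 0 °C; then 16, 0 °C → rt
Reagents that add atoms: methyltriphenylphosphonium bromide, C[P+](c1ccccc1)(c1ccccc1)c1ccccc1.[Br-]
Why: Wittig methylenation of the methyl ketone with the non-stabilised ylide builds the isopropenyl group, and at 0 °C it is expected to outrun enolisation towards C7.

Step 9
Reactants: 17 (3E,7S,8R)-8-(tert-butyldimethylsilyloxy)-4-methyl-7-(prop-1-en-2-yl)undec-3-en-9-yn-1-ol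
Product: 18 (3E,7S,8R)-8-(tert-butyldimethylsilyloxy)-4-methyl-7-(prop-1-en-2-yl)undec-3-en-9-ynal
Conditions: Dess–Martin periodinane, NaHCO3, CH2Cl2, 0 °C
Reagents that add atoms: none
Why: Buffered Dess–Martin oxidation converts the homoallylic alcohol into the β,γ-unsaturated aldehyde without acid or base strong enough to move the olefin into conjugation; the aldehyde is used at once.

Step 10
Reactants: 18 (3E,7S,8R)-8-(tert-butyldimethylsilyloxy)-4-methyl-7-(prop-1-en-2-yl)undec-3-en-9-ynal
Product: 20 (1(10)E,4E,6S,7S)-6-(tert-butyldimethylsilyloxy)germacra-1(10),4,11-trien-3-ol as a mixture of C3 epimers, via triethylsilyl ether 19 (not isolated)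
Conditions: Ni(cod)2 (30 mol%), IMes·HCl (30 mol%), KOt-Bu (30 mol%), Et3SiH (5 equiv), THF, rt, slow addition of 18 (final 5 mM); then HF·pyridine, pyridine, THF, 0 °C
Reagents that add atoms: none
Why: Ni(0)–NHC binds the C4≡C5 alkyne and the C3 aldehyde and couples them oxidatively to a five-membered oxanickelacycle (new C3–C4 bond, nickel on C5 and O); Si–H σ-bond metathesis with Et3SiH puts silicon on oxygen and hydride on nickel, and C5–H reductive elimination releases silyl ether 19, which buffered HF unmasks while the more hindered TBS ether should survive. The closest known reaction type is the nickel-catalysed reductive coupling of aldehydes with alkynes in its intramolecular form, the reductive macrocyclisation of ynals to endocyclic E-allylic alcohols, here asked to close a smaller ring than is usual for it. The ten-membered carbocycle closes in the 10-endo-dig mode, both alkyne carbons ending in the ring. C3 is the only new stereocentre; it is governed by the conformation of the forming ring and is not relied upon, because both epimers give the same enone in step 11. The step needs regioselectivity (C3 to C4 rather than to C5, which would give a nine-membered ring with an exocyclic ethylidene) and ring closure over oligomerisation: the small IMes ligand directs C–C bond formation to the methyl-capped alkyne carbon and away from the branched silyloxy-bearing one, and slow addition at high dilution favours cyclisation. The E geometry of C4=C5 follows from syn addition of C3 and H across the alkyne.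

Step 11
Reactants: 20 (1(10)E,4E,6S,7S)-6-(tert-butyldimethylsilyloxy)germacra-1(10),4,11-trien-3-ol (C3 epimers)
Product: 21 (1(10)E,4E,6S,7S)-6-(tert-butyldimethylsilyloxy)germacra-1(10),4,11-trien-3-one
Conditions: Dess–Martin periodinane, NaHCO3, CH2Cl2, 0 °C → rt
Reagents that add atoms: none
Why: Dess–Martin oxidation of the allylic alcohols merges both C3 epimers into one enone, and the C3 carbonyl also removes the Cope pathway of the ring 1,5-diene.

Step 12
Reactants: 21 (1(10)E,4E,6S,7S)-6-(tert-butyldimethylsilyloxy)germacra-1(10),4,11-trien-3-one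
Product: 22 (1(10)E,3S,4E,6S,7S)-6-(tert-butyldimethylsilyloxy)germacra-1(10),4,11-trien-3-ol
Conditions: (R)-2-methyl-CBS-oxazaborolidine (0.3 equiv), catecholborane, toluene, −78 °C
Reagents that add atoms: none
Why: Corey–Bakshi–Shibata reduction: the α-methyl alkenyl group acts as the large and the C2 methylene as the small carbonyl substituent, so the (R)-catalyst should deliver hydride to give the 3S alcohol under catalyst control, and catecholborane at −78 °C does not hydroborate the olefins.

Step 13
Reactants: 22 (1(10)E,3S,4E,6S,7S)-6-(tert-butyldimethylsilyloxy)germacra-1(10),4,11-trien-3-ol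
Product: 23 (1(10)E,3S,4E,6S,7S)-6-(tert-butyldimethylsilyloxy)germacra-1(10),4,11-trien-3-yl (E)-2-methylbut-2-enoate
Conditions: tiglic acid, DCC, DMAP (cat.), CH2Cl2, 0 °C → rt
Reagents that add atoms: tiglic acid, C/C=C(\C)C(=O)O
Why: Steglich esterification acylates the only free hydroxyl with retention at C3 and avoids the ketene pathway by which the acid chloride with amine bases deconjugates the tigloyl group.

Step 14
Reactants: 23 (1(10)E,3S,4E,6S,7S)-6-(tert-butyldimethylsilyloxy)germacra-1(10),4,11-trien-3-yl (E)-2-methylbut-2-enoate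
Product: 24 (1(10)E,3S,4E,6S,7S)-6-hydroxygermacra-1(10),4,11-trien-3-yl (E)-2-methylbut-2-enoate
Conditions: TBAF, AcOH, THF, 0 °C → rt
Reagents that add atoms: none
Why: Fluoride cleaves the remaining Si–O bond, and acetic acid buffering keeps the medium from attacking the tiglate or isomerising the skipped diene.

Step 15
Reactants: 24 (1(10)E,3S,4E,6S,7S)-6-hydroxygermacra-1(10),4,11-trien-3-yl (E)-2-methylbut-2-enoate
Product: 25 (1(10)E,3S,4R,5R,6R,7S)-4,5-epoxy-6-hydroxygermacra-1(10),11-dien-3-yl (E)-2-methylbut-2-enoate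
Conditions: Ti(Oi-Pr)4 (20 mol%), D-(−)-diisopropyl tartrate (24 mol%), t-BuOOH, 4 Å MS, CH2Cl2, −20 °C
Reagents that add atoms: tert-butyl hydroperoxide, CC(C)(C)OO
Why: Sharpless (titanium–tartrate) hydroxyl-directed epoxidation touches only the allylic C4=C5 olefin; oxygen is delivered syn to the nearly eclipsed C6–O bond with ring carbon C7 on the far face, which for this C6 configuration is the face giving 4R,5R, and D-(−)-tartrate is the matched ligand (erythro rule), so C4 and C5 are set together from C6.

Step 16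
Reactants: 25 (1(10)E,3S,4R,5R,6R,7S)-4,5-epoxy-6-hydroxygermacra-1(10),11-dien-3-yl (E)-2-methylbut-2-enoate
Product: 26 (1(10)E,3S,4R,5R,6R,7S)-6-acetoxy-4,5-epoxygermacra-1(10),11-dien-3-yl (E)-2-methylbut-2-enoate (target)
Conditions: Ac2O, pyridine, DMAP (cat.), CH2Cl2, 0 °C → rt
Reagents that add atoms: acetic anhydride, CC(=O)OC(C)=O
Why: DMAP-catalysed acetylation of the secondary alcohol under basic, non-Lewis-acidic conditions leaves the acid-sensitive epoxy-germacradiene and the tiglate intact and gives the target.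

**Compound list**

1 | pent-3-yn-1-ol | CC#CCCO | starting material
2 | O,C-bis(chlorozirconocene) adduct: (E)-alkenylzirconocene chloride of the zirconium alkoxide of 1 | C/C(=C\CCO[Zr](Cl)(C1C=CC=C1)C1C=CC=C1)[Zr](Cl)(C1C=CC=C1)C1C=CC=C1 | intermediate (not isolated)
3 | (E)-4-iodopent-3-en-1-ol | C/C(I)=C\CCO | intermediate
4 | (R)-4-benzyloxazolidin-2-one | O=C1N[C@H](Cc2ccccc2)CO1 | starting material
5 | (E)-but-2-enoyl chloride | C/C=C/C(Cl)=O | starting material
6 | lithium (R)-4-benzyl-2-oxooxazolidin-3-ide | [Li]N1[C@H](Cc2ccccc2)COC1=O | intermediate (not isolated)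
7 | (R)-4-benzyl-3-[(E)-but-2-enoyl]oxazolidin-2-one | C/C=C/C(=O)N1[C@H](Cc2ccccc2)COC1=O | intermediate
8 | but-2-ynal | CC#CC=O | starting material
9 | (Z)-dibutylboron dienolate of 7 | C=C/C=C(\OB(CCCC)CCCC)N1[C@H](Cc2ccccc2)COC1=O | intermediate (not isolated)
10 | dibutylboron aldolate of 11 | CC#C[C@H](OB(CCCC)CCCC)[C@@H](C=C)C(=O)N1[C@H](Cc2ccccc2)COC1=O | intermediate (not isolated)
11 | (R)-4-benzyl-3-[(2R,3R)-2-ethenyl-3-hydroxyhex-4-ynoyl]oxazolidin-2-one | CC#C[C@H](O)[C@@H](C=C)C(=O)N1[C@H](Cc2ccccc2)COC1=O | intermediate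
12 | (2R,3R)-2-ethenyl-3-hydroxy-N-methoxy-N-methylhex-4-ynamide | CC#C[C@H](O)[C@@H](C=C)C(=O)N(C)OC | intermediate
13 | (2R,3R)-3-(tert-butyldimethylsilyloxy)-2-ethenyl-N-methoxy-N-methylhex-4-ynamide | CC#C[C@H](O[Si](C)(C)C(C)(C)C)[C@@H](C=C)C(=O)N(C)OC | intermediate
14 | (2R,3R)-2-[2-(9-borabicyclo[3.3.1]nonan-9-yl)ethyl]-3-(tert-butyldimethylsilyloxy)-N-methoxy-N-methylhex-4-ynamide | CC#C[C@H](O[Si](C)(C)C(C)(C)C)[C@@H](CCB1C2CCCC1CCC2)C(=O)N(C)OC | intermediate (not isolated)
15 | (2R,5E)-2-[(1R)-1-(tert-butyldimethylsilyloxy)but-2-yn-1-yl]-8-hydroxy-N-methoxy-N,5-dimethyloct-5-enamide | CC#C[C@H](O[Si](C)(C)C(C)(C)C)[C@@H](CC/C(C)=C/CCO)C(=O)N(C)OC | intermediate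
16 | (3R,6E)-3-[(1R)-1-(tert-butyldimethylsilyloxy)but-2-yn-1-yl]-9-hydroxy-6-methylnon-6-en-2-one | CC#C[C@H](O[Si](C)(C)C(C)(C)C)[C@@H](CC/C(C)=C/CCO)C(C)=O | intermediate
17 | (3E,7S,8R)-8-(tert-butyldimethylsilyloxy)-4-methyl-7-(prop-1-en-2-yl)undec-3-en-9-yn-1-ol | CC#C[C@H](O[Si](C)(C)C(C)(C)C)[C@@H](CC/C(C)=C/CCO)C(C)=C | intermediate
18 | (3E,7S,8R)-8-(tert-butyldimethylsilyloxy)-4-methyl-7-(prop-1-en-2-yl)undec-3-en-9-ynal | CC#C[C@H](O[Si](C)(C)C(C)(C)C)[C@@H](CC/C(C)=C/CC=O)C(C)=C | intermediate
19 | (1(10)E,4E,6S,7S)-6-(tert-butyldimethylsilyloxy)-3-(triethylsilyloxy)germacra-1(10),4,11-triene, C3 epimers | C=C(C)[C@@H]1CC/C(C)=C/CC(O[Si](CC)(CC)CC)/C(C)=C/[C@@H]1O[Si](C)(C)C(C)(C)C | intermediate (not isolated)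
20 | (1(10)E,4E,6S,7S)-6-(tert-butyldimethylsilyloxy)germacra-1(10),4,11-trien-3-ol, C3 epimers | C=C(C)[C@@H]1CC/C(C)=C/CC(O)/C(C)=C/[C@@H]1O[Si](C)(C)C(C)(C)C | intermediate
21 | (1(10)E,4E,6S,7S)-6-(tert-butyldimethylsilyloxy)germacra-1(10),4,11-trien-3-one | C=C(C)[C@@H]1CC/C(C)=C/CC(=O)/C(C)=C/[C@@H]1O[Si](C)(C)C(C)(C)C | intermediate
22 | (1(10)E,3S,4E,6S,7S)-6-(tert-butyldimethylsilyloxy)germacra-1(10),4,11-trien-3-ol | C=C(C)[C@@H]1CC/C(C)=C/C[C@H](O)/C(C)=C/[C@@H]1O[Si](C)(C)C(C)(C)C | intermediate
23 | (1(10)E,3S,4E,6S,7S)-6-(tert-butyldimethylsilyloxy)germacra-1(10),4,11-trien-3-yl (E)-2-methylbut-2-enoate | C=C(C)[C@@H]1CC/C(C)=C/C[C@H](OC(=O)/C(C)=C/C)/C(C)=C/[C@@H]1O[Si](C)(C)C(C)(C)C | intermediate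
24 | (1(10)E,3S,4E,6S,7S)-6-hydroxygermacra-1(10),4,11-trien-3-yl (E)-2-methylbut-2-enoate | C=C(C)[C@@H]1CC/C(C)=C/C[C@H](OC(=O)/C(C)=C/C)/C(C)=C/[C@@H]1O | intermediate
25 | (1(10)E,3S,4R,5R,6R,7S)-4,5-epoxy-6-hydroxygermacra-1(10),11-dien-3-yl (E)-2-methylbut-2-enoate | C=C(C)[C@@H]1CC/C(C)=C/C[C@H](OC(=O)/C(C)=C/C)[C@@]2(C)O[C@@H]2[C@@H]1O | intermediate
26 | (1(10)E,3S,4R,5R,6R,7S)-6-acetoxy-4,5-epoxygermacra-1(10),11-dien-3-yl (E)-2-methylbut-2-enoate | C=C(C)[C@@H]1CC/C(C)=C/C[C@H](OC(=O)/C(C)=C/C)[C@@]2(C)O[C@@H]2[C@@H]1OC(C)=O | target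

**Step count and risks**

Total steps: 16. Longest linear sequence: 15 (steps 2–16; step 1 makes the coupling partner 3).

Most likely to fail, in this order:

Step 10. Ring closure may lose to intermolecular coupling, or bond formation may switch to C5 (exo mode), because the endo transition state must already hold an E-olefin inside a ten-membered ring; the skipped enal may also isomerise before it reacts. The fallback replaces the catalytic metallacycle route by a stoichiometric chromium-mediated alkenyl addition. It sets out from 17: hydrozirconation with the Schwartz reagent (zirconium to the methyl-capped alkyne carbon) and iodination would give the (E)-alkenyl iodide F1. Buffered Dess–Martin oxidation would give the iodo-aldehyde F2. Nozaki–Hiyama–Kishi cyclisation (CrCl2, NiCl2 cat., DMSO–THF, high dilution) would then form the same C3–C4 bond and deliver the free allylic alcohols, rejoining the route at 20.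

Step 15. The cis-methyl on C4 crowds the titanium-bound C6 carbinol, so oxygen transfer may be slow, may lose facial control, or the Lewis acid may open the new oxirane transannularly.

Step 12. Hydride delivery may follow the ring's own preferred trajectory instead of the catalyst, giving poor facial selectivity at C3. The fallback sets C3 by invertive esterification instead of by reduction. It sets out from 21: Luche reduction (NaBH4, CeCl3, MeOH, −78 °C) along the ring-preferred trajectory, or the matched (S)-CBS catalyst, would give the (3R)-allylic alcohol F3. A Mitsunobu reaction with tiglic acid (PPh3, DIAD, toluene, 0 °C) should displace at C3 with inversion and rejoin the route at 23.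

Further compounds

F1 | step 10 | (3E,7S,8R,9E)-8-(tert-butyldimethylsilyloxy)-10-iodo-4-methyl-7-(prop-1-en-2-yl)undeca-3,9-dien-1-ol | C/C(I)=C\[C@H](O[Si](C)(C)C(C)(C)C)[C@@H](CC/C(C)=C/CCO)C(C)=C
F2 | step 10 | (3E,7S,8R,9E)-8-(tert-butyldimethylsilyloxy)-10-iodo-4-methyl-7-(prop-1-en-2-yl)undeca-3,9-dienal | C/C(I)=C\[C@H](O[Si](C)(C)C(C)(C)C)[C@@H](CC/C(C)=C/CC=O)C(C)=C
F3 | step 12 | (1(10)E,3R,4E,6S,7S)-6-(tert-butyldimethylsilyloxy)germacra-1(10),4,11-trien-3-ol | C=C(C)[C@@H]1CC/C(C)=C/C[C@@H](O)/C(C)=C/[C@@H]1O[Si](C)(C)C(C)(C)C
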